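## Retrosynthetic overview
1. The furan is bought intact; the tetronic acid is the only ring formed, closed last by Dieckmann condensation of the α-propanoyloxy methyl ester 34.
2. Ester 34 comes from the (R)-1,2-diol 29 via dipropanoate 30, lipase-catalysed removal of the primary ester only, and oxidation of C1 to the ester level.
3. The C25 skeleton of 29 is joined at C8'–C9' by alkylating allylic sulfone 14 (fragment A, carries the stereocentre) with (Z)-allylic bromide 25 (fragment B), followed by palladium-hydride desulfonylation.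
4. Fragment A comes from nerol (6'Z olefin built in): E-selective SeO2 oxidation, cyanomethylation, then L-proline-catalysed α-aminoxylation of aldehyde 7 sets C5 (R).
5. Fragment B comes from 3-bromofuran and oxetane, with the 10'Z olefin made by Wittig reaction of an unstabilized ylide with α-silyloxy ketone 21.

Assumption: side-chain carbons are numbered C1'–C13' outward from the ring, and the 4-hydroxy enol tautomer drawn in the SMILES is the isolated form; the target is (5R).

## Route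

Step 1
Reactants: 1 nerol
Product: 2 tert-butyl{[(2Z)-3,7-dimethylocta-2,6-dien-1-yl]oxy}diphenylsilane
Conditions: t-BuPh2SiCl, imidazole, DMF, 0 °C to rt
Reagents that add atoms: tert-butyl(chloro)diphenylsilane, CC(C)(C)[Si](Cl)(c1ccccc1)c1ccccc1
Why: Silyl protection of the primary allylic alcohol gives an ether that survives the carbanion, hydride, Zn/AcOH and acetalization steps that follow.

Step 2
Reactants: 2 neryl silyl ether
Product: 3 (2E,6Z)-8-[(tert-butyldiphenylsilyl)oxy]-2,6-dimethylocta-2,6-dien-1-ol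
Conditions: SeO2 (0.1 equiv), t-BuOOH (3 equiv), salicylic acid (0.1 equiv), CH2Cl2, 0 °C to rt
Reagents that add atoms: tert-butyl hydroperoxide, CC(C)(C)OO
Why: Catalytic SeO2 allylic oxidation (ene reaction then [2,3] shift) hydroxylates the (E)-methyl of the electron-rich terminal isopropylidene, fixing the 2'E geometry, while the olefin next to the silyloxy group is deactivated.

Step 3
Reactants: 3 allylic alcohol
Product: 4 {[(2Z,6E)-8-bromo-3,7-dimethylocta-2,6-dien-1-yl]oxy}(tert-butyl)diphenylsilane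
Conditions: CBr4, PPh3, CH2Cl2, −20 to 0 °C
Reagents that add atoms: carbon tetrabromide, BrC(Br)(Br)Br
Why: Appel bromination is a neutral SN2 process that gives the primary allylic bromide without transposition or E/Z loss.

Step 4
Reactants: 4 allylic bromide
Product: 5 (4E,8Z)-10-[(tert-butyldiphenylsilyl)oxy]-4,8-dimethyldeca-4,8-dienenitrile
Conditions: LiN(i-Pr)2 (5 equiv), MeCN (5.5 equiv), THF, −78 °C; then 4, −78 to −40 °C
Reagents that add atoms: acetonitrile (used as (cyanomethyl)lithium), CC#N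
Why: SN2 alkylation of excess (cyanomethyl)lithium by the primary allylic bromide adds the two carbons that become C5 and C4 of the ring.

Step 5
Reactants: 5 nitrile
Product: 7 (4E,8Z)-10-[(tert-butyldiphenylsilyl)oxy]-4,8-dimethyldeca-4,8-dienal, via aldimine 6 (not isolated)
Conditions: i-Bu2AlH (1.3 equiv), CH2Cl2, −78 °C; then aq. KNaC4H4O6, then 10% aq. AcOH, 0 °C
Reagents that add atoms: water, O
Why: Partial reduction of the nitrile stops at the N-aluminated imine, so hydrolysis gives the aldehyde without over-reduction.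

Step 6
Reactants: 7 aldehyde
Product: 9 (2R,4E,8Z)-2-(anilinooxy)-10-[(tert-butyldiphenylsilyl)oxy]-4,8-dimethyldeca-4,8-dien-1-ol, via anilinooxy aldehyde 8 (not isolated)
Conditions: L-proline (20 mol %), PhNO (1.0 equiv), DMSO, 20 °C, 30 min; then NaBH4, EtOH, 0 °C
Reagents that add atoms: nitrosobenzene, O=Nc1ccccc1
Why: Proline enamine catalysis (O-selective nitroso aldol, α-aminoxylation) delivers oxygen to one enamine face through the carboxylic-acid hydrogen bond, which with L-proline gives the (R) centre in typically ≥97% ee; immediate NaBH4 reduction prevents epimerization.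

Step 7
Reactants: 9 anilinooxy alcohol
Product: 10 (2R,4E,8Z)-10-[(tert-butyldiphenylsilyl)oxy]-4,8-dimethyldeca-4,8-diene-1,2-diol
Conditions: Zn dust, AcOH–THF (1:3), rt
Reagents that add atoms: none
Why: Dissolving-metal reduction cleaves the weak N–O bond without touching the olefins, the silyl ether or the stereocentre.

Step 8
Reactants: 10 diol
Product: 11 tert-butyl({(2Z,6E)-8-[(4R)-2,2-dimethyl-1,3-dioxolan-4-yl]-3,7-dimethylocta-2,6-dien-1-yl}oxy)diphenylsilane
Conditions: Me2C(OMe)2, pyridinium p-toluenesulfonate (5 mol %), CH2Cl2, rt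
Reagents that add atoms: 2,2-dimethoxypropane, COC(C)(C)OC
Why: Acid-catalysed transketalization masks the 1,2-diol as an acetonide that tolerates n-BuLi and LiBHEt3.

Step 9
Reactants: 11 silyl ether
Product: 12 (2Z,6E)-8-[(4R)-2,2-dimethyl-1,3-dioxolan-4-yl]-3,7-dimethylocta-2,6-dien-1-ol
Conditions: Bu4NF, THF, 0 °C to rt
Reagents that add atoms: none
Why: Fluoride-driven desilylation frees the allylic alcohol under conditions that leave the acetonide intact.

Step 10
Reactants: 12 allylic alcohol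
Product: 13 (4R)-4-[(2E,6Z)-8-bromo-2,6-dimethylocta-2,6-dien-1-yl]-2,2-dimethyl-1,3-dioxolane
Conditions: CBr4, PPh3, 2,6-lutidine, CH2Cl2, −20 °C
Reagents that add atoms: carbon tetrabromide, BrC(Br)(Br)Br
Why: Buffered Appel bromination converts the neryl-type alcohol into its bromide with retention of the Z olefin and without acetal cleavage.

Step 11
Reactants: 13 allylic bromide
Product: 14 (4R)-4-[(2E,6Z)-2,6-dimethyl-8-(4-methylbenzenesulfonyl)octa-2,6-dien-1-yl]-2,2-dimethyl-1,3-dioxolane (fragment A)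
Conditions: p-TolSO2Na, DMF, rt
Reagents that add atoms: sodium 4-methylbenzenesulfinate, Cc1ccc(cc1)S(=O)[O-].[Na+]
Why: SN2 S-alkylation of the sulfinate gives the primary allylic sulfone with the olefin geometry unchanged.

Step 12
Reactants: 15 3-bromofuran; 16 oxetane
Product: 18 3-(furan-3-yl)propan-1-ol, via furan-3-yllithium 17 (not isolated)
Conditions: n-BuLi, THF, −78 °C; then oxetane, BF3·OEt2, −78 °C; aq. NaHCO3
Reagents that add atoms: none
Why: Bromine–lithium exchange at −78 °C gives the 3-lithiofuran without migration to C2, and BF3 activation lets it open oxetane by SN2 to install the three-carbon arm.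

Step 13
Reactants: 18 alcohol
Product: 19 3-(3-iodopropyl)furan
Conditions: I2, PPh3, imidazole, CH2Cl2, 0 °C
Reagents that add atoms: iodine, II
Why: Appel-type iodination (Garegg–Samuelsson conditions) converts the primary alcohol to the iodide under neutral conditions the furan tolerates.

Step 14
Reactants: 19 iodide
Product: 20 [3-(furan-3-yl)propyl]triphenylphosphonium iodide
Conditions: PPh3, MeCN, 80 °C
Reagents that add atoms: triphenylphosphine, c1ccc(cc1)P(c1ccccc1)c1ccccc1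
Why: SN2 quaternization of PPh3 by the primary iodide gives the Wittig salt.

Step 15
Reactants: 20 phosphonium iodide; 21 1-[(tert-butyldimethylsilyl)oxy]propan-2-one
Product: 23 tert-butyl{[(2Z)-5-(furan-3-yl)-2-methylpent-2-en-1-yl]oxy}dimethylsilane, via phosphorus ylide 22 (not isolated)
Conditions: KN(SiMe3)2, THF, −78 °C; then 21, −78 °C to rt
Reagents that add atoms: none
Why: Wittig olefination of an unstabilized, lithium-free ylide with an α-silyloxy methyl ketone (Still's variant) places the ylide chain cis to the CH2OSi group, giving the Z trisubstituted olefin.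

Step 16
Reactants: 23 silyl ether
Product: 24 (2Z)-5-(furan-3-yl)-2-methylpent-2-en-1-ol
Conditions: Bu4NF, THF, 0 °C
Reagents that add atoms: none
Why: Fluoride desilylation releases the (Z)-allylic alcohol; any E isomer is removed here by chromatography.

Step 17
Reactants: 24 allylic alcohol
Product: 25 3-[(3Z)-5-bromo-4-methylpent-3-en-1-yl]furan (fragment B)
Conditions: CBr4, PPh3, CH2Cl2, −20 °C
Reagents that add atoms: carbon tetrabromide, BrC(Br)(Br)Br
Why: Appel bromination gives the primary allylic bromide without acid, so neither the furan nor the Z olefin is affected.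

Step 18
Reactants: 14 sulfone (fragment A); 25 bromide (fragment B)
Product: 27 (4R)-4-[(2E,6Z,10Z)-13-(furan-3-yl)-2,6,10-trimethyl-8-(4-methylbenzenesulfonyl)trideca-2,6,10-trien-1-yl]-2,2-dimethyl-1,3-dioxolane (mixture of C8 epimers), via lithiated sulfone 26 (not isolated)
Conditions: n-BuLi (1.05 equiv), THF, −78 °C; then 25, −78 to −20 °C
Reagents that add atoms: none
Why: The allylic sulfonyl carbanion alkylates at its α-carbon by SN2 on the primary allylic bromide (Julia-type sulfone coupling), forming C8'–C9' with all three olefin geometries retained; the new sulfone-bearing centre is removed in the next step.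

Step 19
Reactants: 27 coupled sulfone
Product: 28 (4R)-4-[(2E,6Z,10Z)-13-(furan-3-yl)-2,6,10-trimethyltrideca-2,6,10-trien-1-yl]-2,2-dimethyl-1,3-dioxolane
Conditions: PdCl2(Ph2PCH2CH2CH2PPh2) (5 mol %), LiBHEt3 (3 equiv), THF, 0 °C
Reagents that add atoms: none
Why: Palladium-catalysed reductive desulfonylation ionizes the allylic sulfone to a π-allyl complex of zerovalent-palladium origin and delivers hydride to the less substituted terminus (C8'), keeping the C6'=C7' olefin in place and Z.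

Step 20
Reactants: 28 acetonide
Product: 29 (2R,4E,8Z,12Z)-15-(furan-3-yl)-4,8,12-trimethylpentadeca-4,8,12-triene-1,2-diol
Conditions: AcOH–H2O–THF (3:1:1), 40 °C
Reagents that add atoms: none
Why: Mild acid-catalysed acetal hydrolysis frees the diol under conditions a 3-alkylfuran and trisubstituted olefins tolerate.

Step 21
Reactants: 29 diol
Product: 30 (2R,4E,8Z,12Z)-15-(furan-3-yl)-4,8,12-trimethylpentadeca-4,8,12-triene-1,2-diyl dipropanoate
Conditions: (EtCO)2O, pyridine, 4-(dimethylamino)pyridine (cat.), CH2Cl2, rt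
Reagents that add atoms: propanoic anhydride, CCC(=O)OC(=O)CC
Why: Nucleophile-catalysed acylation esterifies both hydroxyls, installing the propanoyl unit that will become C2, C3 and the C3 methyl.

Step 22
Reactants: 30 dipropanoate
Product: 31 (2R,4E,8Z,12Z)-15-(furan-3-yl)-1-hydroxy-4,8,12-trimethylpentadeca-4,8,12-trien-2-yl propanoate
Conditions: lipase (immobilized Candida antarctica lipase B), n-BuOH (5 equiv), t-BuOMe, 30 °C
Reagents that add atoms: none
Why: Lipase-catalysed transesterification (alcoholysis) cleaves the primary ester far faster than the hindered secondary one, and the neutral conditions avoid the 2→1 acyl migration that base would cause.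

Step 23
Reactants: 31 primary alcohol
Product: 32 (2R,4E,8Z,12Z)-15-(furan-3-yl)-4,8,12-trimethyl-1-oxopentadeca-4,8,12-trien-2-yl propanoate
Conditions: Dess–Martin periodinane, NaHCO3, CH2Cl2, 0 °C
Reagents that add atoms: none
Why: Buffered Dess–Martin oxidation gives the α-acyloxy aldehyde without epimerization and leaves the furan and olefins alone.

Step 24
Reactants: 32 aldehyde
Product: 33 (2R,4E,8Z,12Z)-15-(furan-3-yl)-4,8,12-trimethyl-2-(propanoyloxy)pentadeca-4,8,12-trienoic acid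
Conditions: NaClO2, NaH2PO4, 2-methyl-2-butene (30 equiv), t-BuOH–H2O, 0 °C
Reagents that add atoms: sodium chlorite, [Na+].[O-]Cl=O
Why: Pinnick oxidation converts the aldehyde to the acid at pH ~4, with the large excess of 2-methyl-2-butene scavenging HOCl before it reaches the furan or olefins.

Step 25
Reactants: 33 acid
Product: 34 methyl (2R,4E,8Z,12Z)-15-(furan-3-yl)-4,8,12-trimethyl-2-(propanoyloxy)pentadeca-4,8,12-trienoate
Conditions: Me3SiCHN2, MeOH–toluene (1:4), 0 °C
Reagents that add atoms: (trimethylsilyl)diazomethane, C[Si](C)(C)C=[N+]=[N-]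
Why: Diazoalkane O-methylation esterifies the acid under neutral conditions, so the α-stereocentre and the propanoate are untouched.

Step 26
Reactants: 34 α-propanoyloxy methyl ester
Product: 35 (5R)-5-[(2E,6Z,10Z)-13-(furan-3-yl)-2,6,10-trimethyltrideca-2,6,10-trien-1-yl]-4-hydroxy-3-methylfuran-2(5H)-one
Conditions: LiN(SiMe3)2 (2.5 equiv), THF, −78 to −20 °C; then cold 1 M HCl
Reagents that add atoms: none
Why: Dieckmann (intramolecular Claisen) condensation of the kinetically formed propanoate enolate onto the methyl ester closes the ring, and the resulting tetronate anion protects C5 from deprotonation, so the (R) centre is carried through.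

## Compound list
1 | nerol, (2Z)-3,7-dimethylocta-2,6-dien-1-ol | CC(C)=CCC/C(C)=C\CO | starting material
2 | tert-butyl{[(2Z)-3,7-dimethylocta-2,6-dien-1-yl]oxy}diphenylsilane | CC(C)=CCC/C(C)=C\CO[Si](c1ccccc1)(c1ccccc1)C(C)(C)C | intermediate
3 | (2E,6Z)-8-[(tert-butyldiphenylsilyl)oxy]-2,6-dimethylocta-2,6-dien-1-ol | OC/C(C)=C/CC/C(C)=C\CO[Si](c1ccccc1)(c1ccccc1)C(C)(C)C | intermediate
4 | {[(2Z,6E)-8-bromo-3,7-dimethylocta-2,6-dien-1-yl]oxy}(tert-butyl)diphenylsilane | BrC/C(C)=C/CC/C(C)=C\CO[Si](c1ccccc1)(c1ccccc1)C(C)(C)C | intermediate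
5 | (4E,8Z)-10-[(tert-butyldiphenylsilyl)oxy]-4,8-dimethyldeca-4,8-dienenitrile | N#CCC/C(C)=C/CC/C(C)=C\CO[Si](c1ccccc1)(c1ccccc1)C(C)(C)C | intermediate
6 | (4E,8Z)-10-[(tert-butyldiphenylsilyl)oxy]-4,8-dimethyldeca-4,8-dien-1-imine (aldimine, not isolated) | N=CCC/C(C)=C/CC/C(C)=C\CO[Si](c1ccccc1)(c1ccccc1)C(C)(C)C | intermediate
7 | (4E,8Z)-10-[(tert-butyldiphenylsilyl)oxy]-4,8-dimethyldeca-4,8-dienal | O=CCC/C(C)=C/CC/C(C)=C\CO[Si](c1ccccc1)(c1ccccc1)C(C)(C)C | intermediate
8 | (2R,4E,8Z)-2-(anilinooxy)-10-[(tert-butyldiphenylsilyl)oxy]-4,8-dimethyldeca-4,8-dienal (not isolated) | O=C[C@H](ONc1ccccc1)C/C(C)=C/CC/C(C)=C\CO[Si](c1ccccc1)(c1ccccc1)C(C)(C)C | intermediate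
9 | (2R,4E,8Z)-2-(anilinooxy)-10-[(tert-butyldiphenylsilyl)oxy]-4,8-dimethyldeca-4,8-dien-1-ol | OC[C@H](ONc1ccccc1)C/C(C)=C/CC/C(C)=C\CO[Si](c1ccccc1)(c1ccccc1)C(C)(C)C | intermediate
10 | (2R,4E,8Z)-10-[(tert-butyldiphenylsilyl)oxy]-4,8-dimethyldeca-4,8-diene-1,2-diol | OC[C@H](O)C/C(C)=C/CC/C(C)=C\CO[Si](c1ccccc1)(c1ccccc1)C(C)(C)C | intermediate
11 | tert-butyl({(2Z,6E)-8-[(4R)-2,2-dimethyl-1,3-dioxolan-4-yl]-3,7-dimethylocta-2,6-dien-1-yl}oxy)diphenylsilane | CC1(C)OC[C@@H](C/C(C)=C/CC/C(C)=C\CO[Si](c2ccccc2)(c2ccccc2)C(C)(C)C)O1 | intermediate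
12 | (2Z,6E)-8-[(4R)-2,2-dimethyl-1,3-dioxolan-4-yl]-3,7-dimethylocta-2,6-dien-1-ol | CC1(C)OC[C@@H](C/C(C)=C/CC/C(C)=C\CO)O1 | intermediate
13 | (4R)-4-[(2E,6Z)-8-bromo-2,6-dimethylocta-2,6-dien-1-yl]-2,2-dimethyl-1,3-dioxolane | CC1(C)OC[C@@H](C/C(C)=C/CC/C(C)=C\CBr)O1 | intermediate
14 | (4R)-4-[(2E,6Z)-2,6-dimethyl-8-(4-methylbenzenesulfonyl)octa-2,6-dien-1-yl]-2,2-dimethyl-1,3-dioxolane (fragment A) | CC1(C)OC[C@@H](C/C(C)=C/CC/C(C)=C\CS(=O)(=O)c2ccc(C)cc2)O1 | intermediate
15 | 3-bromofuran | Brc1ccoc1 | starting material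
16 | oxetane | C1COC1 | starting material
17 | furan-3-yllithium (not isolated) | [Li]c1ccoc1 | intermediate
18 | 3-(furan-3-yl)propan-1-ol | OCCCc1ccoc1 | intermediate
19 | 3-(3-iodopropyl)furan | ICCCc1ccoc1 | intermediate
20 | [3-(furan-3-yl)propyl]triphenylphosphonium iodide | [I-].c1ccc(cc1)[P+](CCCc1ccoc1)(c1ccccc1)c1ccccc1 | intermediate
21 | 1-[(tert-butyldimethylsilyl)oxy]propan-2-one | CC(=O)CO[Si](C)(C)C(C)(C)C | starting material
22 | [3-(furan-3-yl)propylidene]triphenylphosphorane (ylide, not isolated) | c1ccc(cc1)P(=CCCc1ccoc1)(c1ccccc1)c1ccccc1 | intermediate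
23 | tert-butyl{[(2Z)-5-(furan-3-yl)-2-methylpent-2-en-1-yl]oxy}dimethylsilane | CC(C)(C)[Si](C)(C)OC/C(C)=C\CCc1ccoc1 | intermediate
24 | (2Z)-5-(furan-3-yl)-2-methylpent-2-en-1-ol | OC/C(C)=C\CCc1ccoc1 | intermediate
25 | 3-[(3Z)-5-bromo-4-methylpent-3-en-1-yl]furan (fragment B) | BrC/C(C)=C\CCc1ccoc1 | intermediate
26 | α-lithio derivative of sulfone 14 (lithium on the carbon bearing sulfur, not isolated) | CC1(C)OC[C@@H](C/C(C)=C/CC/C(C)=C\C([Li])S(=O)(=O)c2ccc(C)cc2)O1 | intermediate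
27 | (4R)-4-[(2E,6Z,10Z)-13-(furan-3-yl)-2,6,10-trimethyl-8-(4-methylbenzenesulfonyl)trideca-2,6,10-trien-1-yl]-2,2-dimethyl-1,3-dioxolane (C8 epimers) | CC1(C)OC[C@@H](C/C(C)=C/CC/C(C)=C\C(C/C(C)=C\CCc2ccoc2)S(=O)(=O)c2ccc(C)cc2)O1 | intermediate
28 | (4R)-4-[(2E,6Z,10Z)-13-(furan-3-yl)-2,6,10-trimethyltrideca-2,6,10-trien-1-yl]-2,2-dimethyl-1,3-dioxolane | CC1(C)OC[C@@H](C/C(C)=C/CC/C(C)=C\CC/C(C)=C\CCc2ccoc2)O1 | intermediate
29 | (2R,4E,8Z,12Z)-15-(furan-3-yl)-4,8,12-trimethylpentadeca-4,8,12-triene-1,2-diol | OC[C@H](O)C/C(C)=C/CC/C(C)=C\CC/C(C)=C\CCc1ccoc1 | intermediate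
30 | (2R,4E,8Z,12Z)-15-(furan-3-yl)-4,8,12-trimethylpentadeca-4,8,12-triene-1,2-diyl dipropanoate | CCC(=O)OC[C@H](OC(=O)CC)C/C(C)=C/CC/C(C)=C\CC/C(C)=C\CCc1ccoc1 | intermediate
31 | (2R,4E,8Z,12Z)-15-(furan-3-yl)-1-hydroxy-4,8,12-trimethylpentadeca-4,8,12-trien-2-yl propanoate | OC[C@H](OC(=O)CC)C/C(C)=C/CC/C(C)=C\CC/C(C)=C\CCc1ccoc1 | intermediate
32 | (2R,4E,8Z,12Z)-15-(furan-3-yl)-4,8,12-trimethyl-1-oxopentadeca-4,8,12-trien-2-yl propanoate | O=C[C@H](OC(=O)CC)C/C(C)=C/CC/C(C)=C\CC/C(C)=C\CCc1ccoc1 | intermediate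
33 | (2R,4E,8Z,12Z)-15-(furan-3-yl)-4,8,12-trimethyl-2-(propanoyloxy)pentadeca-4,8,12-trienoic acid | OC(=O)[C@H](OC(=O)CC)C/C(C)=C/CC/C(C)=C\CC/C(C)=C\CCc1ccoc1 | intermediate
34 | methyl (2R,4E,8Z,12Z)-15-(furan-3-yl)-4,8,12-trimethyl-2-(propanoyloxy)pentadeca-4,8,12-trienoate | COC(=O)[C@H](OC(=O)CC)C/C(C)=C/CC/C(C)=C\CC/C(C)=C\CCc1ccoc1 | intermediate
35 | (5R)-5-[(2E,6Z,10Z)-13-(furan-3-yl)-2,6,10-trimethyltrideca-2,6,10-trien-1-yl]-4-hydroxy-3-methylfuran-2(5H)-one | CC1=C(O)[C@@H](C/C(C)=C/CC/C(C)=C\CC/C(C)=C\CCc2ccoc2)OC1=O | target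

## Step count and risk
Total step count: 26. Longest linear sequence: 20 steps (steps 1–11, then 18–26); the fragment B branch is steps 12–17.

Step 15 (Wittig reaction; the Z:E ratio may be too low to purify at 24). The fallback sets out from 18 and comes back at 24. Alcohol 18 is oxidized with Dess–Martin periodinane to 3-(furan-3-yl)propanal F1. Separately, achiral methyl [bis(2,2,2-trifluoroethoxy)phosphoryl]acetate is C-methylated (KOt-Bu, MeI) to methyl 2-[bis(2,2,2-trifluoroethoxy)phosphoryl]propanoate F2. Still–Gennari olefination of F1 with F2 (KN(SiMe3)2, 18-crown-6, THF, −78 °C) gives methyl (2Z)-5-(furan-3-yl)-2-methylpent-2-enoate F3, and i-Bu2AlH reduction of F3 gives alcohol 24.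

Step 22 (lipase alcoholysis; turnover may be slow on this long lipophilic diester, or some 2→1 acyl migration may occur). The fallback sets out from 29 and comes back at 31, differentiating the hydroxyls chemically. t-BuMe2SiCl/imidazole at −20 °C silylates only the primary hydroxyl to give (2R,4E,8Z,12Z)-1-[(tert-butyldimethylsilyl)oxy]-15-(furan-3-yl)-4,8,12-trimethylpentadeca-4,8,12-trien-2-ol F4. Acylation with (EtCO)2O and 4-(dimethylamino)pyridine gives (2R,4E,8Z,12Z)-1-[(tert-butyldimethylsilyl)oxy]-15-(furan-3-yl)-4,8,12-trimethylpentadeca-4,8,12-trien-2-yl propanoate F5. HF·pyridine in THF/pyridine at 0 °C (acidic, so no acyl migration) removes the silyl group to give 31.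

Step 26 (Dieckmann condensation; partial racemization at C5 or ester cleavage instead of cyclization). The fallback sets out from 29 and comes back at 35, building the ring by aldol, oxidation and lactonization instead; it also avoids the chlorite oxidation of step 24.
- t-BuMe2SiOSO2CF3/2,6-lutidine converts 29 to (2R,4E,8Z,12Z)-1,2-bis[(tert-butyldimethylsilyl)oxy]-15-(furan-3-yl)-4,8,12-trimethylpentadeca-4,8,12-triene F6.
- HF·pyridine/pyridine in THF at 0 °C frees only the primary hydroxyl, giving (2R,4E,8Z,12Z)-2-[(tert-butyldimethylsilyl)oxy]-15-(furan-3-yl)-4,8,12-trimethylpentadeca-4,8,12-trien-1-ol F7.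
- Dess–Martin oxidation gives (2R,4E,8Z,12Z)-2-[(tert-butyldimethylsilyl)oxy]-15-(furan-3-yl)-4,8,12-trimethylpentadeca-4,8,12-trienal F8.
- Aldol addition of the lithium enolate of ethyl propanoate (LiN(i-Pr)2, THF, −78 °C) gives ethyl (4R,6E,10Z,14Z)-4-[(tert-butyldimethylsilyl)oxy]-17-(furan-3-yl)-3-hydroxy-2,6,10,14-tetramethylheptadeca-6,10,14-trienoate F9 as a mixture of C2/C3 epimers.
- Dess–Martin oxidation gives ethyl (4R,6E,10Z,14Z)-4-[(tert-butyldimethylsilyl)oxy]-17-(furan-3-yl)-2,6,10,14-tetramethyl-3-oxoheptadeca-6,10,14-trienoate F10.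
- Bu4NF buffered with AcOH removes the silyl group, and the freed γ-hydroxy β-keto ester lactonizes to 35.

Further compounds
F1 | step 15 | 3-(furan-3-yl)propanal | O=CCCc1ccoc1
F2 | step 15 | methyl 2-[bis(2,2,2-trifluoroethoxy)phosphoryl]propanoate | COC(=O)C(C)P(=O)(OCC(F)(F)F)OCC(F)(F)F
F3 | step 15 | methyl (2Z)-5-(furan-3-yl)-2-methylpent-2-enoate | COC(=O)/C(C)=C\CCc1ccoc1
F4 | step 22 | (2R,4E,8Z,12Z)-1-[(tert-butyldimethylsilyl)oxy]-15-(furan-3-yl)-4,8,12-trimethylpentadeca-4,8,12-trien-2-ol | CC(C)(C)[Si](C)(C)OC[C@H](O)C/C(C)=C/CC/C(C)=C\CC/C(C)=C\CCc1ccoc1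
F5 | step 22 | (2R,4E,8Z,12Z)-1-[(tert-butyldimethylsilyl)oxy]-15-(furan-3-yl)-4,8,12-trimethylpentadeca-4,8,12-trien-2-yl propanoate | CC(C)(C)[Si](C)(C)OC[C@H](OC(=O)CC)C/C(C)=C/CC/C(C)=C\CC/C(C)=C\CCc1ccoc1
F6 | step 26 | (2R,4E,8Z,12Z)-1,2-bis[(tert-butyldimethylsilyl)oxy]-15-(furan-3-yl)-4,8,12-trimethylpentadeca-4,8,12-triene | CC(C)(C)[Si](C)(C)OC[C@H](O[Si](C)(C)C(C)(C)C)C/C(C)=C/CC/C(C)=C\CC/C(C)=C\CCc1ccoc1
F7 | step 26 | (2R,4E,8Z,12Z)-2-[(tert-butyldimethylsilyl)oxy]-15-(furan-3-yl)-4,8,12-trimethylpentadeca-4,8,12-trien-1-ol | OC[C@H](O[Si](C)(C)C(C)(C)C)C/C(C)=C/CC/C(C)=C\CC/C(C)=C\CCc1ccoc1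
F8 | step 26 | (2R,4E,8Z,12Z)-2-[(tert-butyldimethylsilyl)oxy]-15-(furan-3-yl)-4,8,12-trimethylpentadeca-4,8,12-trienal | O=C[C@H](O[Si](C)(C)C(C)(C)C)C/C(C)=C/CC/C(C)=C\CC/C(C)=C\CCc1ccoc1
F9 | step 26 | ethyl (4R,6E,10Z,14Z)-4-[(tert-butyldimethylsilyl)oxy]-17-(furan-3-yl)-3-hydroxy-2,6,10,14-tetramethylheptadeca-6,10,14-trienoate | CCOC(=O)C(C)C(O)[C@H](O[Si](C)(C)C(C)(C)C)C/C(C)=C/CC/C(C)=C\CC/C(C)=C\CCc1ccoc1
F10 | step 26 | ethyl (4R,6E,10Z,14Z)-4-[(tert-butyldimethylsilyl)oxy]-17-(furan-3-yl)-2,6,10,14-tetramethyl-3-oxoheptadeca-6,10,14-trienoate | CCOC(=O)C(C)C(=O)[C@H](O[Si](C)(C)C(C)(C)C)C/C(C)=C/CC/C(C)=C\CC/C(C)=C\CCc1ccoc1
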